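A last reading is easily taken for an end, and at the meeting on this flask the analyst warned that the dusk run was still rising at its last reading.

- dusk: J 0.80 M (in portions, 4); G 0.40 M; X 1.6 M; run made earlier; portions every 1.0 h
- flask: J 0.80 M (in portions, 4); G 0.400 M; X 0.800 M; time 15 d; the portions of J follow each other after 1.0 h, the first at the start

dusk run (percent of the J charged)

| time / h | L / % | E / % |
|---|---|---|
| 5.00 | 11.9 | 3.5 |
| 12.0 | 12.8 | 11.7 |
| 25.0 | 8.2 | 21.6 |
| 40.0 | 6.3 | 25.5 |

(readings scatter by 1 percentage point)

- the analysis behind the earlier runs scatters by 1 percentage point, standard deviation
- the reaction counts as stopped when no species that holds the J changes by six tenths of a point or more over the second half of the time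
- no earlier run changes the charge of X; that part of a forecast is a guess

- at 15 d, what has stopped the reaction, if anything has (all of J has reacted / G has run out first / forward and back rates have come level / it is still moving)
- how much L there is at 15 d, in percent of the J charged
- how much E there is at 15 d, in percent of the J charged

The analyst reported L plus E at 31.8% after 40.0 h, against 29.8% at 25.0 h, so she took the later figure as a floor. The chair asked whether E took a second G. She thought not, since L plus 2 times E would come to 57.3% of the J charged, above the 50.0% that G allows. The meeting therefore counted one G per J, with G as the limiting reagent.

The kineticist proposed carrying one number. With G down to 36.4% and X up to 116% of their charges, she got 5.94 for the level quotient, which is the fraction of J turned to L and E over the fraction of J left, times the fraction of X over the fraction of G, times the X charge over the G charge. Being taken from a rising reading, it too was a floor.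

The bench objected that this flask holds 0.800 M of X against 1.6 M, a change no earlier run tests, and the kineticist accepted that as a guess. Solved for the flask's charges, the quotient gave L plus E of at least 36.7%, below the ceiling, with G at 26.7% of its charge. The ratio of E to L, read as 4.05 at the last reading and 2.63 before it, split that into E of at least 29.4% and L near 7.27%, the latter an estimate and not a bound, since a larger sum raises L while a larger ratio lowers it. The chair minuted forward and back rates level at 15 d, which is 9.00 times the dusk run's length.

The forecast also says forward and back rates have come level, with L 6.5% (5% to 8%) and E 31.5% (27.5% to 36%), higher in E than the meeting's floor, and it warns that “the X effect is extrapolated”.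

The flask gives forward and back rates have come level, with L 5.07% and E 35.1%.

    J + G ⇌ X + L (K = 1.80, k = 0.304 M⁻¹ h⁻¹)
    L + G ⇌ X + D (K = 3.20, k = 0.123 M⁻¹ h⁻¹)
    D + G ⇌ X + Z (K = 89.5, k = 0.0186 M⁻¹ h⁻¹)
    L ⇌ E (K = 6.90, k = 0.102 h⁻¹)

At 15.0 d this flask holds J 58.6%, G 13.7% and X 143%, each of its own charge, so its level quotient is 14.3, above the floor. The neighbour flask with 0.24 M of G gives 14.2 from its simulated end, so the quotient held when the G charge changed. The using up of G is the main reason this flask stops short: the same run without it converts 81.8% of J, against 41.4%.

The runs are simulated from invented constants, and the scatter is random.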